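**Retrosynthetic overview**

1. Target 23 comes from dibenzoate 22 by hydrogenolysis of five benzyl ethers; 22 from the C1/C2 catechol 21; 21 from arene 20, whose four central oxygens carry three kinds of mask (C4, C5 benzyl; C1 MOM; C2 tert-butyl).
2. The strategy rests on the central hexasubstituted benzene ring (C1, C2 benzoate carbons; C3 aryl; C4, C5 hydroxyl carbons; C6 aryl). The run C1–C2–C3–C4 (O, O, aryl, O) is the four-carbon ring of an arylated squarate, and C5–C6 is an α-aryl-β-benzyloxyvinyl unit. The ring-forming bond is C4–C5, made by thermal 4π opening and 6π closure of cyclobutenone 16.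
3. 16 comes from vinyllithium 14 and arylcyclobutenedione 6 (C1–C6 bond), followed by MOM capture of the alkoxide; 6 from di-tert-butyl squarate 2 and the aryllithium of 1 (C3–aryl bond), then (CF3CO)2O.
4. 14 comes from bromo enol ether 13, made from enol ether 11 (Wittig of aldehyde 9 with the ylide derived from benzyl chloromethyl ether 7) by bromination and dehydrobromination.
5. Ring order: only the central arene is formed (step 6); the four-membered ring and all outer benzene rings are purchased.

Key step: step 6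

Remark on the chemistry: the central-ring numbering C1–C6 of the overview is kept in all intermediates; every cyclobutenone with a quaternary carbinol carbon is racemic, which is immaterial because step 6 removes that centre.

**Route**

Step 1
Reactants: 1 1-(benzyloxy)-4-bromobenzene; 2 di-tert-butyl squarate
Product: 6 3-[4-(benzyloxy)phenyl]-4-tert-butoxycyclobut-3-ene-1,2-dione, via 4-benzyloxyphenyllithium 3 (not isolated), via lithium carbinolate 4 (not isolated), via carbinol trifluoroacetate 5 (not isolated)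
Conditions: n-BuLi, THF, −78 °C; then 2, −78 °C; then (CF3CO)2O, −78 → 0 °C; aq. NaHCO3
Reagents that add atoms: none
Why: Bromine–lithium exchange gives the aryllithium, which adds 1,2 to one squarate carbonyl, and trifluoroacetylation of the carbinolate triggers ionisation with allylic transposition and loss of the tert-butyl cation from the vinylogous ester oxygen (the standard squarate to 3-substituted 4-alkoxycyclobutenedione sequence), leaving one tert-butoxy group in place.

Step 2
Reactants: 7 benzyl chloromethyl ether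
Product: 8 (benzyloxymethyl)triphenylphosphonium chloride
Conditions: PPh3, toluene, 80 °C
Reagents that add atoms: triphenylphosphine, c1ccc(P(c2ccccc2)c2ccccc2)cc1
Why: SN2 quaternisation of triphenylphosphine by the reactive α-chloro ether should give the alkoxymethyl Wittig salt, which precipitates.

Step 3
Reactants: 8 (benzyloxymethyl)triphenylphosphonium chloride; 9 4-(benzyloxy)benzaldehyde
Product: 11 1-(benzyloxy)-4-[2-(benzyloxy)ethenyl]benzene (E/Z mixture), via benzyloxymethylidene phosphorane 10 (not isolated)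
Conditions: NaN(SiMe3)2, THF, 0 °C; then 9, 0 °C → rt
Reagents that add atoms: none
Why: Wittig olefination with the non-stabilised alkoxymethyl ylide converts the aldehyde into the enol ether, and the E/Z mixture is acceptable because the next step erases this geometry.

Step 4
Reactants: 11 1-(benzyloxy)-4-[2-(benzyloxy)ethenyl]benzene
Product: 13 1-(benzyloxy)-4-[(Z)-2-(benzyloxy)-1-bromoethenyl]benzene, via vicinal dibromide 12 (not isolated)
Conditions: Br2 (1.0 equiv), CH2Cl2, −78 °C; then Et3N, −78 °C → rt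
Reagents that add atoms: bromine, BrBr
Why: Electrophilic addition of bromine to the enol ether gives the α,β-dibromo ether and base-induced dehydrobromination (benzylic hydrogen and anomeric bromide, through the oxocarbenium ion) returns the β-bromo enol ether, a known addition–elimination bromination of enol ethers; the Z isomer (bromine cis to benzyloxy, aryl trans to it) should be favoured sterically and is purified on base-washed silica.

Step 5
Reactants: 13 1-(benzyloxy)-4-[(Z)-2-(benzyloxy)-1-bromoethenyl]benzene; 6 3-[4-(benzyloxy)phenyl]-4-tert-butoxycyclobut-3-ene-1,2-dione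
Product: 16 racemic 2-[4-(benzyloxy)phenyl]-4-{(Z)-2-(benzyloxy)-1-[4-(benzyloxy)phenyl]ethenyl}-3-tert-butoxy-4-(methoxymethoxy)cyclobut-2-en-1-one, via vinyllithium 14 (not isolated), via lithium alkoxide 15 (not isolated)
Conditions: t-BuLi (2 equiv), THF, −78 °C; then 6, −78 °C; then MeOCH2Cl, −78 → 0 °C
Reagents that add atoms: chloromethyl methyl ether, COCCl
Why: Bromine–lithium exchange proceeds with retention to the oxygen-chelated vinyllithium (lithium cis to benzyloxy, the configuration that resists β-elimination), which adds 1,2 to the ketone-like carbonyl next to the tert-butoxy carbon of 6 (the other carbonyl is a deactivated vinylogous ester), and the tertiary lithium alkoxide is O-alkylated by the chloromethyl ether (Williamson-type acetal formation); the new quaternary centre forms as a racemate and is destroyed in step 6.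

Step 6
Reactants: 16 racemic 2-[4-(benzyloxy)phenyl]-4-{(Z)-2-(benzyloxy)-1-[4-(benzyloxy)phenyl]ethenyl}-3-tert-butoxy-4-(methoxymethoxy)cyclobut-2-en-1-one
Product: 19 6-(benzyloxy)-2,5-bis[4-(benzyloxy)phenyl]-3-tert-butoxy-4-(methoxymethoxy)phenol, via dienylketene 17 (not isolated), via cyclohexadienone 18 (not isolated)
Conditions: toluene (degassed, 0.02 M), 110 °C
Reagents that add atoms: none
Why: Heating cleaves the C4–C1 bond of the cyclobutenone by conrotatory 4π electrocyclic opening, and the methoxymethoxy donor on C1 rotates outward, so the alkenyl group turns inward and dienylketene 17 has C5 next to the ketene carbon C4. Thermal disrotatory 6π electrocyclisation then forms the C4–C5 bond and closes the six-membered carbocycle as cyclohexa-2,4-dienone 18, whose C5 hydrogen moves to O4 on tautomerisation to give phenol 19. The closest known reaction type is the thermal ring expansion of squarate-derived 4-alkenyl-4-oxycyclobutenones to para-oxygenated phenols, applied here to an α-aryl-β-benzyloxyalkenyl group. No stereocentre is formed and the racemic quaternary centre of 16 disappears. C5 is the oxygen-bearing and therefore not the nucleophilic carbon of the enol ether, so the closure is expected to draw on the strongly electrophilic sp ketene carbon, which has no inside substituent to clash with the inward benzyloxy group of the Z enol ether, on vinylogous donation from the C2 tert-butoxy group to C5 and on stabilisation of developing positive charge at C6 by the 4-benzyloxyphenyl group. The one selectivity needed is outward rotation of the C1 oxygen, secured by its donor character, while the substituent order is already fixed in 16 and both enol ether geometries would lead to 19.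

Step 7
Reactants: 19 6-(benzyloxy)-2,5-bis[4-(benzyloxy)phenyl]-3-tert-butoxy-4-(methoxymethoxy)phenol
Product: 20 1,2-bis(benzyloxy)-3,6-bis[4-(benzyloxy)phenyl]-4-tert-butoxy-5-(methoxymethoxy)benzene
Conditions: BnBr, K2CO3, DMF, rt → 50 °C
Reagents that add atoms: benzyl bromide, BrCc1ccccc1
Why: Williamson etherification of the single free phenol (C4–OH) gives C4 and C5 the same hydrogenolysable group while C1 and C2 stay acid-labile.

Step 8
Reactants: 20 1,2-bis(benzyloxy)-3,6-bis[4-(benzyloxy)phenyl]-4-tert-butoxy-5-(methoxymethoxy)benzene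
Product: 21 4,5-bis(benzyloxy)-3,6-bis[4-(benzyloxy)phenyl]benzene-1,2-diol
Conditions: CF3CO2H/CH2Cl2 (1:2), H2O (5 equiv), 0 °C → rt, argon
Reagents that add atoms: none
Why: Acidolysis cleaves the aryl tert-butyl ether by E1 loss of isobutene and hydrolyses the methoxymethyl acetal, whereas benzyl aryl ethers should withstand trifluoroacetic acid at room temperature, so only the C1/C2 catechol is unmasked.

Step 9
Reactants: 21 4,5-bis(benzyloxy)-3,6-bis[4-(benzyloxy)phenyl]benzene-1,2-diol
Product: 22 4,5-bis(benzyloxy)-3,6-bis[4-(benzyloxy)phenyl]-1,2-phenylene dibenzoate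
Conditions: BzCl, pyridine, DMAP (cat.), CH2Cl2, 0 °C → rt
Reagents that add atoms: benzoyl chloride, O=C(Cl)c1ccccc1
Why: DMAP-catalysed acylation of the two catechol hydroxyls, the only free OH groups in 21, places the benzoates on C1 and C2.

Step 10
Reactants: 22 4,5-bis(benzyloxy)-3,6-bis[4-(benzyloxy)phenyl]-1,2-phenylene dibenzoate
Product: 23 4,5-dihydroxy-3,6-bis(4-hydroxyphenyl)-1,2-phenylene dibenzoate (CNP0216579.0)
Conditions: H2 (1 atm), 10% Pd/C, THF/EtOAc, rt
Reagents that add atoms: none
Why: Catalytic hydrogenolysis removes all five benzyl ethers while aryl benzoates are inert, and the benzoates cannot migrate because the aryl-bearing carbons C3 and C6 separate them from the freed hydroxyls at C4 and C5.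

**Compound list**

1 | 1-(benzyloxy)-4-bromobenzene | Brc1ccc(OCc2ccccc2)cc1 | starting material
2 | di-tert-butyl squarate (3,4-di-tert-butoxycyclobut-3-ene-1,2-dione) | CC(C)(C)OC1=C(OC(C)(C)C)C(=O)C1=O | starting material
3 | 4-(benzyloxy)phenyllithium (not isolated) | [Li]c1ccc(OCc2ccccc2)cc1 | intermediate
4 | lithium 1-[4-(benzyloxy)phenyl]-2,3-di-tert-butoxy-4-oxocyclobut-2-en-1-olate, racemic (not isolated) | [Li]OC1(c2ccc(OCc3ccccc3)cc2)C(OC(C)(C)C)=C(OC(C)(C)C)C1=O | intermediate
5 | 1-[4-(benzyloxy)phenyl]-2,3-di-tert-butoxy-4-oxocyclobut-2-en-1-yl trifluoroacetate, racemic (not isolated) | O=C(OC1(c2ccc(OCc3ccccc3)cc2)C(OC(C)(C)C)=C(OC(C)(C)C)C1=O)C(F)(F)F | intermediate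
6 | 3-[4-(benzyloxy)phenyl]-4-tert-butoxycyclobut-3-ene-1,2-dione | O=C1C(=O)C(c2ccc(OCc3ccccc3)cc2)=C1OC(C)(C)C | intermediate
7 | benzyl chloromethyl ether | ClCOCc1ccccc1 | starting material
8 | (benzyloxymethyl)triphenylphosphonium chloride | [Cl-].c1ccc(COC[P+](c2ccccc2)(c2ccccc2)c2ccccc2)cc1 | intermediate
9 | 4-(benzyloxy)benzaldehyde | O=Cc1ccc(OCc2ccccc2)cc1 | starting material
10 | (benzyloxymethylidene)triphenylphosphorane (not isolated) | c1ccc(COC=P(c2ccccc2)(c2ccccc2)c2ccccc2)cc1 | intermediate
11 | 1-(benzyloxy)-4-[2-(benzyloxy)ethenyl]benzene, E/Z mixture | c1ccc(COC=Cc2ccc(OCc3ccccc3)cc2)cc1 | intermediate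
12 | 1-(benzyloxy)-4-[2-(benzyloxy)-1,2-dibromoethyl]benzene, diastereomer mixture (not isolated) | BrC(OCc1ccccc1)C(Br)c1ccc(OCc2ccccc2)cc1 | intermediate
13 | 1-(benzyloxy)-4-[(Z)-2-(benzyloxy)-1-bromoethenyl]benzene (Br cis to OBn) | Br/C(c1ccc(OCc2ccccc2)cc1)=C\OCc1ccccc1 | intermediate
14 | {2-(benzyloxy)-1-[4-(benzyloxy)phenyl]ethenyl}lithium, Li cis to OBn (not isolated) | [Li]/C(c1ccc(OCc2ccccc2)cc1)=C\OCc1ccccc1 | intermediate
15 | lithium alkoxide of the 4-alkenyl-4-hydroxycyclobutenone, racemic, Z enol ether (not isolated) | O=C1C(c2ccc(OCc3ccccc3)cc2)=C(OC(C)(C)C)C1(O[Li])/C(c1ccc(OCc2ccccc2)cc1)=C\OCc1ccccc1 | intermediate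
16 | racemic 2-[4-(benzyloxy)phenyl]-4-{(Z)-2-(benzyloxy)-1-[4-(benzyloxy)phenyl]ethenyl}-3-tert-butoxy-4-(methoxymethoxy)cyclobut-2-en-1-one | O=C1C(c2ccc(OCc3ccccc3)cc2)=C(OC(C)(C)C)C1(OCOC)/C(c1ccc(OCc2ccccc2)cc1)=C\OCc1ccccc1 | intermediate
17 | dienylketene O=C4=C3(Ar)–C2(OtBu)=C1(OMOM)–C6(Ar)=C5H(OBn), C3 and C6 cis on C2=C1, C1 and OBn cis on C6=C5 (not isolated) | O=C=C(c1ccc(OCc2ccccc2)cc1)/C(OC(C)(C)C)=C(OCOC)\C(c1ccc(OCc2ccccc2)cc1)=C/OCc1ccccc1 | intermediate
18 | 6-(benzyloxy)-2,5-bis[4-(benzyloxy)phenyl]-3-tert-butoxy-4-(methoxymethoxy)cyclohexa-2,4-dien-1-one, racemic (not isolated) | O=C1C(c2ccc(OCc3ccccc3)cc2)=C(OC(C)(C)C)C(OCOC)=C(c2ccc(OCc3ccccc3)cc2)C1OCc1ccccc1 | intermediate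
19 | 6-(benzyloxy)-2,5-bis[4-(benzyloxy)phenyl]-3-tert-butoxy-4-(methoxymethoxy)phenol | Oc1c(-c2ccc(OCc3ccccc3)cc2)c(OC(C)(C)C)c(OCOC)c(-c2ccc(OCc3ccccc3)cc2)c1OCc1ccccc1 | intermediate
20 | 1,2-bis(benzyloxy)-3,6-bis[4-(benzyloxy)phenyl]-4-tert-butoxy-5-(methoxymethoxy)benzene | COCOc1c(OC(C)(C)C)c(-c2ccc(OCc3ccccc3)cc2)c(OCc2ccccc2)c(OCc2ccccc2)c1-c1ccc(OCc2ccccc2)cc1 | intermediate
21 | 4,5-bis(benzyloxy)-3,6-bis[4-(benzyloxy)phenyl]benzene-1,2-diol | Oc1c(O)c(-c2ccc(OCc3ccccc3)cc2)c(OCc2ccccc2)c(OCc2ccccc2)c1-c1ccc(OCc2ccccc2)cc1 | intermediate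
22 | 4,5-bis(benzyloxy)-3,6-bis[4-(benzyloxy)phenyl]-1,2-phenylene dibenzoate | O=C(Oc1c(OC(=O)c2ccccc2)c(-c2ccc(OCc3ccccc3)cc2)c(OCc2ccccc2)c(OCc2ccccc2)c1-c1ccc(OCc2ccccc2)cc1)c1ccccc1 | intermediate
23 | 4,5-dihydroxy-3,6-bis(4-hydroxyphenyl)-1,2-phenylene dibenzoate (CNP0216579.0) | O=C(Oc1c(OC(=O)c2ccccc2)c(-c2ccc(O)cc2)c(O)c(O)c1-c1ccc(O)cc1)c1ccccc1 | target

**Step count**

Total steps: 10. Longest linear sequence: 9 steps (steps 2 to 10, from benzyl chloromethyl ether 7); step 1 supplies dione 6 as the convergent partner.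

**Steps most likely to fail**

Step 6. The benzyloxy group of the Z enol ether sits on the inside of the closing triene and C5 is not the nucleophilic end of the enol ether. Formation of the C4–C5 bond may therefore be slow enough for the dienylketene to dimerise, be intercepted by adventitious nucleophiles or reclose, and isobutene may be lost from the tert-butyl ether at the temperature needed. The fallback sets out from 6 and comes back at 20; it forms the ring with an alkenyl group that lacks the C5 oxygen and adds that oxygen afterwards. 4'-Benzyloxyacetophenone is condensed with 2,4,6-triisopropylbenzenesulfonylhydrazide to the trisylhydrazone F1. A Shapiro reaction (n-BuLi, 2 equiv, THF, −78 → 0 °C) gives 1-[4-(benzyloxy)phenyl]ethenyllithium F2, which adds to 6 as in step 5. The lithium alkoxide F3 is captured with MeOCH2Cl to give the 4-(1-arylethenyl) MOM ether F4. Heating in toluene opens F4 to dienylketene F5, which closes through an unsubstituted CH2 terminus to cyclohexadienone F6 and tautomerises to the C5-unsubstituted phenol F7. Ortho-oxygenation of F7 with 2-iodoxybenzoic acid (DMF, rt) at C5, its only free ortho position, should give ortho-quinone F8. Na2S2O4 reduces it to catechol F9, and BnBr/K2CO3 in DMF benzylates both hydroxyls to give 20.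

Step 5. The hindered tertiary lithium alkoxide may be O-alkylated too slowly at low temperature, and on warming it can ring-open or revert while residual organolithium consumes the chloromethyl ether. The fallback sets out from 15 and comes back at 16; it separates addition from protection. The cold mixture is quenched with aqueous NH4Cl and the tertiary carbinol F10 is isolated. The acetal is then installed in a separate amine-base operation (MeOCH2Cl, iPr2NEt, CH2Cl2, rt) to give 16. Should the β-alkoxy vinyllithium itself prove too short-lived, the sequence through F1 to F9 avoids it altogether.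

Step 4. The dehydrobromination may give poor control of the enol ether geometry, and bromine may attack the benzyloxyphenyl ring. The E bromide would be wasted because its vinyllithium eliminates lithium benzyloxide. The fallback sets out from 1 and comes back at 14; it fixes the geometry by chelated enolisation and not by elimination. Aryllithium 3 (from 1 as in step 1) is acylated with 2-(benzyloxy)-N-methoxy-N-methylacetamide to give 2-(benzyloxy)-1-[4-(benzyloxy)phenyl]ethanone F11. KN(SiMe3)2 in THF at −78 °C gives the chelated potassium Z enolate F12, and PhNTf2 converts it into the enol triflate F13 (triflate cis to benzyloxy). Stannylation with Me3SnSnMe3, Pd(PPh3)4 and LiCl in THF at 60 °C gives the vinylstannane F14 with retention. Tin–lithium exchange with MeLi (THF, −78 °C) then delivers 14 for step 5.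

**Further compounds**

F1 | step 6 | 4'-benzyloxyacetophenone 2,4,6-triisopropylbenzenesulfonylhydrazone | C/C(c1ccc(OCc2ccccc2)cc1)=N\NS(=O)(=O)c1c(C(C)C)cc(C(C)C)cc1C(C)C
F2 | step 6 | 1-[4-(benzyloxy)phenyl]ethenyllithium | [Li]C(=C)c1ccc(OCc2ccccc2)cc1
F3 | step 6 | lithium alkoxide of the 4-(1-arylethenyl)-4-hydroxycyclobutenone, racemic | O=C1C(c2ccc(OCc3ccccc3)cc2)=C(OC(C)(C)C)C1(O[Li])C(=C)c1ccc(OCc2ccccc2)cc1
F4 | step 6 | racemic 2-[4-(benzyloxy)phenyl]-4-{1-[4-(benzyloxy)phenyl]ethenyl}-3-tert-butoxy-4-(methoxymethoxy)cyclobut-2-en-1-one | O=C1C(c2ccc(OCc3ccccc3)cc2)=C(OC(C)(C)C)C1(OCOC)C(=C)c1ccc(OCc2ccccc2)cc1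
F5 | step 6 | dienylketene with unsubstituted CH2 terminus | O=C=C(c1ccc(OCc2ccccc2)cc1)/C(OC(C)(C)C)=C(OCOC)\C(=C)c1ccc(OCc2ccccc2)cc1
F6 | step 6 | 2,5-bis[4-(benzyloxy)phenyl]-3-tert-butoxy-4-(methoxymethoxy)cyclohexa-2,4-dien-1-one | O=C1CC(c2ccc(OCc3ccccc3)cc2)=C(OCOC)C(OC(C)(C)C)=C1c1ccc(OCc2ccccc2)cc1
F7 | step 6 | 2,5-bis[4-(benzyloxy)phenyl]-3-tert-butoxy-4-(methoxymethoxy)phenol | Oc1cc(-c2ccc(OCc3ccccc3)cc2)c(OCOC)c(OC(C)(C)C)c1-c1ccc(OCc2ccccc2)cc1
F8 | step 6 | 3,6-bis[4-(benzyloxy)phenyl]-4-tert-butoxy-5-(methoxymethoxy)cyclohexa-3,5-diene-1,2-dione | O=C1C(=O)C(c2ccc(OCc3ccccc3)cc2)=C(OCOC)C(OC(C)(C)C)=C1c1ccc(OCc2ccccc2)cc1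
F9 | step 6 | 3,6-bis[4-(benzyloxy)phenyl]-4-tert-butoxy-5-(methoxymethoxy)benzene-1,2-diol | Oc1c(O)c(-c2ccc(OCc3ccccc3)cc2)c(OCOC)c(OC(C)(C)C)c1-c1ccc(OCc2ccccc2)cc1
F10 | step 5 | racemic 2-[4-(benzyloxy)phenyl]-4-{(Z)-2-(benzyloxy)-1-[4-(benzyloxy)phenyl]ethenyl}-3-tert-butoxy-4-hydroxycyclobut-2-en-1-one | O=C1C(c2ccc(OCc3ccccc3)cc2)=C(OC(C)(C)C)C1(O)/C(c1ccc(OCc2ccccc2)cc1)=C\OCc1ccccc1
F11 | step 4 | 2-(benzyloxy)-1-[4-(benzyloxy)phenyl]ethanone | O=C(COCc1ccccc1)c1ccc(OCc2ccccc2)cc1
F12 | step 4 | potassium (Z)-2-(benzyloxy)-1-[4-(benzyloxy)phenyl]ethenolate | [K]O/C(c1ccc(OCc2ccccc2)cc1)=C\OCc1ccccc1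
F13 | step 4 | (Z)-2-(benzyloxy)-1-[4-(benzyloxy)phenyl]ethenyl trifluoromethanesulfonate | FC(F)(F)S(=O)(=O)O/C(c1ccc(OCc2ccccc2)cc1)=C\OCc1ccccc1
F14 | step 4 | {2-(benzyloxy)-1-[4-(benzyloxy)phenyl]ethenyl}trimethylstannane, Sn cis to OBn | C[Sn](C)(C)/C(c1ccc(OCc2ccccc2)cc1)=C\OCc1ccccc1
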